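The slowness of the south run in its later days was my way into the flask.

| flask | left-handed substrate | right-handed substrate | partner | free catalyst | impurity | remark |
|---|---|---|---|---|---|---|
| south-east | 12 mM | 12 mM | 14.4 mM | 24 µM | 5.4 µM | the very flask that is asked about, followed so far |
| south | 12 mM | 12 mM | 14.4 mM | 24 µM | 2.7 µM | run made earlier |
| flask | 12 mM | 12 mM | 14.4 mM | 24 µM | 5.4 µM |  |
south-east run (percent of the left-handed substrate and right-handed substrate together charged)

| time / h | left-handed product / % | left-handed substrate / % |
|---|---|---|
| 2.00 | 0 | 49.9 |
| 6.00 | 0.4 | 47.0 |
| 12.0 | 2.3 | 48.0 |
| 15.0 | 2.5 | 46.2 |
| 25.0 | 7.1 | 45.4 |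

south run (percent of the left-handed substrate and right-handed substrate together charged)

| time / d | left-handed product / % | left-handed substrate / % |
|---|---|---|
| 0.250 | 0 | 48.4 |
| 0.500 | 2.2 | 47.3 |
| 1.04 | 8.9 | 43.4 |
| 1.67 | 10.2 | 39.8 |
| 4.00 | 16.5 | 32.6 |

(scatter of a reading: 1 percentage point)
- free catalyst is single-handed; left-handed substrate and right-handed substrate are mirror images of each other, charged as a racemate, each of them at the stated concentration
- steps under discussion: partner + free catalyst + left-handed substrate -> free catalyst + left-handed product; free catalyst + impurity -> spent catalyst; partner + free catalyst + right-handed substrate -> free catalyst + right-handed product; partner <-> dormant form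
- no earlier run changes the charge of partner; that part of a forecast is a guess
- apparent order in partner when 20 % of the left-handed substrate and right-handed substrate together are converted (percent change of the rate of making left-handed product for one percent more partner charged)

The product step runs as k·c(partner)·c(free catalyst)·c(left-handed substrate). At fixed conversion and fixed catalyst, c(left-handed substrate) and the partner used stay put when more partner is charged. A richer charge gets there sooner, so the integral of c(partner) over time stays put too, and with it the dormant form made, as long as its back step is small. The order is then charged partner over free partner left.

I got that ratio two ways. First, the balance, with one exit for partner: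

used at the asked conversion = 4.80 mM, ratio = 1.50

Second, the south run's rates, taking product gained and substrate lost together:

0.250 d to 1.67 d: 1.59 mM d⁻¹, partner by balance 13.0 mM

1.67 d to 4.00 d: 0.695 mM d⁻¹, partner by balance 11.1 mM

late partner from the rates = 6.92 mM, ratio = 2.08

On that late stretch the balance says 1.30, so the two ways parted. Impurity, the limiting reagent against the catalyst, could take 11.2 % of it in the south run, less than the 37.7 % shortfall in partner. So I judged that the balance cheats, and I took the dormant form as a second exit for partner. I committed to the south run's rate figure as my estimate for the flask of its leverage, charged partner over free partner left, though it is a rough reading from another run, with 1 percentage point on each reading, and from a stretch that ended short of the asked conversion.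

The forecast gave 1.5, in its words: “this is a guess”. The flask gave 1.9, beside my leverage of 2.08.

    partner + free catalyst + left-handed substrate → free catalyst + left-handed product (k = 21000 L² mol⁻² h⁻¹)
    free catalyst + impurity → spent catalyst (k = 8.20 × 10⁵ L mol⁻¹ h⁻¹)
    partner + free catalyst + right-handed substrate → free catalyst + right-handed product (k = 410 L² mol⁻² h⁻¹)
    partner ⇌ dormant form (K = 0.760, k = 0.00210 h⁻¹)

In the flask at 5.00 d, partner went into left-handed product 1.4 times as fast as into the dormant form by that step's forward rate alone, with half-lives of 10 d and 14 d. The flask then held 52 % of its charged partner beside 2.17 mM of dormant form, a leverage of 1.92.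

Readings and results are calculated for substances that don't exist; scatter was added.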